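## Retrosynthetic overview

1. The two esters come off last (9-acetate, then 8-isovalerate), leaving the 8,9-diol 6,12-olide.
2. Key disconnection: C7 is excised as a geminal double homoenolate (a β,β-dianion equivalent of methyl methacrylate, reagent methyl 3-bromo-2-(bromomethyl)acrylate) stitched between the two aldehyde carbons C8 and C6. C7–C8 is made first (In, chelation control), C6–C7 second (CrCl2, ring-closing, with lactonisation).
3. The C8 aldehyde comes from periodate excision of C5 of 2-C-methyl-D-ribono-1,4-lactone, which supplies C1, C9, C10, C14 and the 9R,10R centres; the C6 aldehyde comes from MnO2 oxidation.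
4. The 3(2H)-furanone comes from an α′-hydroxy ynone, made by adding the acetylide of (Z)-3-methylpent-2-en-4-yn-1-ol (C2–C6, C15) to the lactone.
5. Ring order: furanone first; then the ten-membered carbocycle and the α-methylene-γ-lactone in the same step.

Assumption: locants C1–C15 in names and comments follow the germacrane numbering of the target (C1 ketone, C2=C3 furanone alkene, C4=C5, C6 lactone carbinol, C7, C8 isovalerate, C9 acetate, C10, C11=C13, C12 lactone carbonyl, C14/C15 methyls).

## Route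

Step 1
Reactants: 1 2-C-methyl-D-ribono-1,4-lactone
Product: 2 (3R,4R,5R)-3-hydroxy-3-methyl-4-(triethylsilyloxy)-5-[(triethylsilyloxy)methyl]oxolan-2-one
Conditions: TESCl (2.2 equiv), imidazole, DMF, 0 °C
Reagents that add atoms: triethylsilyl chloride, CC[Si](Cl)(CC)CC
Why: Silyl ether formation; the primary and the secondary hydroxyl are silylated while the tertiary 2-OH (later O10) stays free, and no stereocentre is touched.

Step 2
Reactants: 3 (Z)-3-methylpent-2-en-4-yn-1-ol
Product: 4 triethyl{[(2Z)-3-methylpent-2-en-4-yn-1-yl]oxy}silane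
Conditions: TESCl, imidazole, CH2Cl2, 0 °C
Reagents that add atoms: triethylsilyl chloride, CC[Si](Cl)(CC)CC
Why: Silyl ether formation; the allylic alcohol is masked because free Z-enynols add to the (activated) alkyne to give furans, and the Z geometry is untouched.

Step 3
Reactants: 2 (3R,4R,5R)-3-hydroxy-3-methyl-4-(triethylsilyloxy)-5-[(triethylsilyloxy)methyl]oxolan-2-one; 4 triethyl{[(2Z)-3-methylpent-2-en-4-yn-1-yl]oxy}silane
Product: 5 (2Z,7R,8R,9R)-7,9-dihydroxy-3,7-dimethyl-1,8,10-tris(triethylsilyloxy)dec-2-en-4-yn-6-one (open form of the alkynyl lactol)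
Conditions: 4 (2.2 equiv), n-BuLi (2.1 equiv), THF, −78 °C; then 2, −78 → −20 °C; aq NH4Cl
Reagents that add atoms: none
Why: 1,2-Addition of a lithium acetylide to a γ-lactone stops at the lithium lactolate (one equivalent of acetylide is spent on the tertiary OH), so work-up gives the α′-hydroxy ynone/lactol; C9 and C10 come unchanged from the sugar and C10 is quaternary, so nothing can epimerise.

Step 4
Reactants: 5 (2Z,7R,8R,9R)-7,9-dihydroxy-3,7-dimethyl-1,8,10-tris(triethylsilyloxy)dec-2-en-4-yn-6-one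
Product: 7 (2R)-2-[(1R,2R)-2,3-dihydroxy-1-(triethylsilyloxy)propyl]-5-[(2Z)-4-hydroxybut-2-en-2-yl]-2-methylfuran-3(2H)-one, via tris-TES furanone 6 (not isolated)
Conditions: Et2NH, EtOH, rt; evaporate; AcOH–THF–H2O (3:1:1), rt
Reagents that add atoms: none
Why: Amine-mediated oxa-Michael cyclisation (5-endo, through the β-enaminone) of the α′-hydroxy ynone closes the 3(2H)-furanone through O10 only, because O9 is silylated; dilute acetic acid then hydrolyses the two primary TES ethers while the neopentyl secondary 9-OTES survives (selective silyl ether hydrolysis).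

Step 5
Reactants: 7 (2R)-2-[(1R,2R)-2,3-dihydroxy-1-(triethylsilyloxy)propyl]-5-[(2Z)-4-hydroxybut-2-en-2-yl]-2-methylfuran-3(2H)-one
Product: 8 (2S)-2-{(2R)-5-[(2Z)-4-hydroxybut-2-en-2-yl]-2-methyl-3-oxo-2,3-dihydrofuran-2-yl}-2-(triethylsilyloxy)acetaldehyde
Conditions: NaIO4, THF–pH 7 buffer, 0 °C → rt
Reagents that add atoms: none
Why: Malaprade glycol cleavage removes the superfluous sugar carbon as formaldehyde and unveils C8 as the aldehyde; the 9-OTES group prevents a second cleavage and C9 is not affected under neutral conditions.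

Step 6
Reactants: 9 methyl 2-(bromomethyl)acrylate
Product: 11 methyl (2Z)-3-bromo-2-(bromomethyl)prop-2-enoate, via tribromide 10 (not isolated)
Conditions: Br2, CH2Cl2, 0 °C; then DBU (1.05 equiv), −20 → 0 °C
Reagents that add atoms: bromine, BrBr
Why: Bromine addition to the acrylate followed by E2 dehydrobromination (tertiary α-bromide, β-hydrogen of one CH2Br arm) gives the β-bromo-α-(bromomethyl)acrylate, a C7 building block that can act twice as a homoenolate.

Step 7
Reactants: 8 (2S)-2-{(2R)-5-[(2Z)-4-hydroxybut-2-en-2-yl]-2-methyl-3-oxo-2,3-dihydrofuran-2-yl}-2-(triethylsilyloxy)acetaldehyde; 11 methyl (2Z)-3-bromo-2-(bromomethyl)prop-2-enoate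
Product: 14 methyl (2Z,4S,5R)-2-(bromomethyl)-4,5-dihydroxy-5-{(2R)-5-[(2Z)-4-hydroxybut-2-en-2-yl]-2-methyl-3-oxo-2,3-dihydrofuran-2-yl}pent-2-enoate, via hydroxy aldehyde 12 (not isolated), via secondary allylic bromide 13 (not isolated)
Conditions: 1 M HCl–THF (1:4), rt; then In powder (1.5 equiv), 11 (3 equiv), THF–H2O, rt, sonication; then NaBr, rt
Reagents that add atoms: none
Why: Proposed new method: indium inserts into the allylic C–Br bond of 11 to give a γ-bromoallylindium, a homoenolate whose ester β-carbon (C7) adds to the α-hydroxy aldehyde 12 held in an In(III) chelate between O8 and O9, so attack comes from the face opposite the bulky C10 branch (Cram-chelate) and sets C8 syn to the 9-OH; bromide then shifts the secondary allylic bromide 13 by SN2′ to the conjugated primary bromide 14, and indium is kept limiting against 11 so that the product bromide is not reduced; the closest known reaction types are indium Barbier additions of 2-(bromomethyl)acrylates to unprotected α-hydroxy aldehydes in water and γ-additions of 3-bromoallylindium reagents to aldehydes.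

Step 8
Reactants: 14 methyl (2Z,4S,5R)-2-(bromomethyl)-4,5-dihydroxy-5-{(2R)-5-[(2Z)-4-hydroxybut-2-en-2-yl]-2-methyl-3-oxo-2,3-dihydrofuran-2-yl}pent-2-enoate
Product: 15 methyl (2Z,4S,5R)-2-(bromomethyl)-4,5-dihydroxy-5-{(2R)-2-methyl-3-oxo-5-[(2Z)-4-oxobut-2-en-2-yl]-2,3-dihydrofuran-2-yl}pent-2-enoate
Conditions: MnO2 (20 equiv), CH2Cl2, rt, dark
Reagents that add atoms: none
Why: Allylic oxidation with MnO2 converts only the primary dienylic alcohol into the Z-enal; the secondary alcohol next to the electron-poor acrylate and the neopentyl 9-OH react far more slowly.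

Step 9
Reactants: 15 methyl (2Z,4S,5R)-2-(bromomethyl)-4,5-dihydroxy-5-{(2R)-2-methyl-3-oxo-5-[(2Z)-4-oxobut-2-en-2-yl]-2,3-dihydrofuran-2-yl}pent-2-enoate
Product: 17 (6R,7R,8S,9R,10R)-8,9-dihydroxy-1-oxo-3,10-epoxygermacra-2,4(Z),11(13)-trien-12,6-olide, via seco hydroxy ester 16 (not isolated)
Conditions: CrCl2 (10 equiv), THF, slow addition of 15 (final 1 mM), rt; aq NH4Cl
Reagents that add atoms: none
Why: Intramolecular Nozaki–Hiyama (chromium Barbier) allylation in which CrCl2 turns the allylic bromide into a 2-(methoxycarbonyl)allylchromium, a homoenolate whose ester β-carbon C7 attacks the C6 aldehyde through a chair transition state that gives the anti adduct (trans-lactone, as in intermolecular CrCl2 reactions of 2-(bromomethyl)alk-2-enoates); the aldehyde should approach C7 anti to the bulky C9 branch with H8 eclipsing the alkene (A1,3 strain), which sets C6 and C7 relative to C8, and the chromium 6-alkoxide then lactonises onto the methyl ester while the neutral 8-OH does not.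

Step 10
Reactants: 17 (6R,7R,8S,9R,10R)-8,9-dihydroxy-1-oxo-3,10-epoxygermacra-2,4(Z),11(13)-trien-12,6-olide
Product: 18 (6R,7S,8S,9R,10R)-9-hydroxy-8-(3-methylbutanoyloxy)-1-oxo-3,10-epoxygermacra-2,4(Z),11(13)-trien-12,6-olide
Conditions: isovaleryl chloride (1.1 equiv), pyridine, CH2Cl2, −30 → 0 °C
Reagents that add atoms: isovaleryl chloride, CC(C)CC(=O)Cl
Why: Regioselective acylation; the 9-OH is neopentyl (next to quaternary C10) whereas the 8-OH is the less hindered secondary alcohol, so one equivalent of acid chloride at low temperature esterifies O8 without touching a stereocentre.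

Step 11
Reactants: 18 (6R,7S,8S,9R,10R)-9-hydroxy-8-(3-methylbutanoyloxy)-1-oxo-3,10-epoxygermacra-2,4(Z),11(13)-trien-12,6-olide
Product: 19 (6R,7S,8S,9R,10R)-9-acetoxy-8-(3-methylbutanoyloxy)-1-oxo-3,10-epoxygermacra-2,4(Z),11(13)-trien-12,6-olide
Conditions: Ac2O, DMAP (cat.), pyridine, CH2Cl2, 0 °C → rt
Reagents that add atoms: acetic anhydride, CC(=O)OC(C)=O
Why: DMAP-catalysed acetylation of the remaining hindered secondary alcohol under mild base (to avoid retro-aldol at the β-hydroxy ketone); no stereocentre is touched.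

## Compound list

1 | 2-C-methyl-D-ribono-1,4-lactone, (3R,4R,5R)-3,4-dihydroxy-5-(hydroxymethyl)-3-methyloxolan-2-one | C[C@]1(O)C(=O)O[C@H](CO)[C@H]1O | starting material
2 | (3R,4R,5R)-3-hydroxy-3-methyl-4-(triethylsilyloxy)-5-[(triethylsilyloxy)methyl]oxolan-2-one | C[C@]1(O)C(=O)O[C@H](CO[Si](CC)(CC)CC)[C@H]1O[Si](CC)(CC)CC | intermediate
3 | (Z)-3-methylpent-2-en-4-yn-1-ol | C#C/C(C)=C\CO | starting material
4 | triethyl{[(2Z)-3-methylpent-2-en-4-yn-1-yl]oxy}silane | C#C/C(C)=C\CO[Si](CC)(CC)CC | intermediate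
5 | (2Z,7R,8R,9R)-7,9-dihydroxy-3,7-dimethyl-1,8,10-tris(triethylsilyloxy)dec-2-en-4-yn-6-one (open ynone form; in equilibrium with its furanose lactol) | CC[Si](CC)(CC)OC/C=C(/C)C#CC(=O)[C@](C)(O)[C@H](O[Si](CC)(CC)CC)[C@H](O)CO[Si](CC)(CC)CC | intermediate
6 | (2R)-2-[(1R,2R)-2-hydroxy-1,3-bis(triethylsilyloxy)propyl]-2-methyl-5-[(2Z)-4-(triethylsilyloxy)but-2-en-2-yl]furan-3(2H)-one | CC[Si](CC)(CC)OC/C=C(/C)C1=CC(=O)[C@](C)(O1)[C@H](O[Si](CC)(CC)CC)[C@H](O)CO[Si](CC)(CC)CC | intermediate (not isolated)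
7 | (2R)-2-[(1R,2R)-2,3-dihydroxy-1-(triethylsilyloxy)propyl]-5-[(2Z)-4-hydroxybut-2-en-2-yl]-2-methylfuran-3(2H)-one | OC/C=C(/C)C1=CC(=O)[C@](C)(O1)[C@H](O[Si](CC)(CC)CC)[C@H](O)CO | intermediate
8 | (2S)-2-{(2R)-5-[(2Z)-4-hydroxybut-2-en-2-yl]-2-methyl-3-oxo-2,3-dihydrofuran-2-yl}-2-(triethylsilyloxy)acetaldehyde | OC/C=C(/C)C1=CC(=O)[C@](C)(O1)[C@H](O[Si](CC)(CC)CC)C=O | intermediate
9 | methyl 2-(bromomethyl)acrylate | C=C(CBr)C(=O)OC | starting material
10 | methyl 2,3-dibromo-2-(bromomethyl)propanoate | COC(=O)C(Br)(CBr)CBr | intermediate (not isolated)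
11 | methyl (2Z)-3-bromo-2-(bromomethyl)prop-2-enoate | COC(=O)/C(CBr)=C/Br | intermediate
12 | (2S)-2-hydroxy-2-{(2R)-5-[(2Z)-4-hydroxybut-2-en-2-yl]-2-methyl-3-oxo-2,3-dihydrofuran-2-yl}acetaldehyde | OC/C=C(/C)C1=CC(=O)[C@](C)(O1)[C@H](O)C=O | intermediate (not isolated)
13 | methyl (4R,5R)-3-bromo-4,5-dihydroxy-5-{(2R)-5-[(2Z)-4-hydroxybut-2-en-2-yl]-2-methyl-3-oxo-2,3-dihydrofuran-2-yl}-2-methylidenepentanoate (both C3 epimers; the centre is erased in the next event) | OC/C=C(/C)C1=CC(=O)[C@](C)(O1)[C@H](O)[C@@H](O)C(Br)C(=C)C(=O)OC | intermediate (not isolated)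
14 | methyl (2Z,4S,5R)-2-(bromomethyl)-4,5-dihydroxy-5-{(2R)-5-[(2Z)-4-hydroxybut-2-en-2-yl]-2-methyl-3-oxo-2,3-dihydrofuran-2-yl}pent-2-enoate | OC/C=C(/C)C1=CC(=O)[C@](C)(O1)[C@H](O)[C@@H](O)/C=C(\CBr)C(=O)OC | intermediate
15 | methyl (2Z,4S,5R)-2-(bromomethyl)-4,5-dihydroxy-5-{(2R)-2-methyl-3-oxo-5-[(2Z)-4-oxobut-2-en-2-yl]-2,3-dihydrofuran-2-yl}pent-2-enoate | O=C/C=C(/C)C1=CC(=O)[C@](C)(O1)[C@H](O)[C@@H](O)/C=C(\CBr)C(=O)OC | intermediate
16 | methyl (6R,7S,8S,9R,10R)-6,8,9-trihydroxy-1-oxo-3,10-epoxygermacra-2,4(Z),11(13)-trien-12-oate (formed as its chromium 6-alkoxide) | O[C@@H]1/C=C(/C)C2=CC(=O)[C@](C)(O2)[C@H](O)[C@@H](O)[C@H]1C(=C)C(=O)OC | intermediate (not isolated)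
17 | (6R,7R,8S,9R,10R)-8,9-dihydroxy-1-oxo-3,10-epoxygermacra-2,4(Z),11(13)-trien-12,6-olide (same spatial arrangement as the target; the C7 descriptor differs only through CIP priorities) | C=C1C(=O)O[C@@H]2/C=C(/C)C3=CC(=O)[C@](C)(O3)[C@H](O)[C@@H](O)[C@@H]12 | intermediate
18 | (6R,7S,8S,9R,10R)-9-hydroxy-8-(3-methylbutanoyloxy)-1-oxo-3,10-epoxygermacra-2,4(Z),11(13)-trien-12,6-olide | C=C1C(=O)O[C@@H]2/C=C(/C)C3=CC(=O)[C@](C)(O3)[C@H](O)[C@@H](OC(=O)CC(C)C)[C@@H]12 | intermediate
19 | (6R,7S,8S,9R,10R)-9-acetoxy-8-(3-methylbutanoyloxy)-1-oxo-3,10-epoxygermacra-2,4(Z),11(13)-trien-12,6-olide (CNP0255553.1) | C=C1C(=O)O[C@@H]2/C=C(/C)C3=CC(=O)[C@](C)(O3)[C@H](OC(C)=O)[C@@H](OC(=O)CC(C)C)[C@@H]12 | target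

## Step count and risks

Total step count: 11. Longest linear sequence: 9 (steps 1, 3, 4, 5, 7, 8, 9, 10, 11; the branch through step 2 is equally long).

The three steps most likely to fail:

**Step 7 (indium addition of the γ-bromo reagent).** Bromide 14 may not survive: indium can reduce it further, and its γ-hydroxyl sits cis to the CH2Br group and can close a dihydrofuran. The fallback supplies the second aldehyde before the first allylation, so that the bromohydrin is consumed inside the molecule as soon as it forms. It sets out from 8. MnO2 oxidises the allylic alcohol to the silyloxy dialdehyde F1. Aqueous HCl removes the silyl group to give the hydroxy dialdehyde F2. Indium (excess) and 11 in aqueous THF, diluted after the first stage, add first to the chelating α-hydroxy aldehyde to give the bromohydrin enal F3, and after a second indium insertion add intramolecularly to the enal. This comes back to the route at 16, which is lactonised with PPTS to 17. The C6/C7 outcome of the indium closure would have to be checked, since indium often favours the syn adduct.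

**Step 9 (chromium ring closure).** The closure may give oligomers or the wrong face at C6/C7.

**Step 10 (regioselective isovaleroylation of the diol).** If the macrocyclic diol is acylated unselectively, the ester is put on before ring closure, where the two hydroxyls differ more (allylic 8-OH against neopentyl 9-OH). It sets out from 15. Isovaleryl chloride with 2,4,6-collidine at −40 °C (a base that does not attack the allylic bromide) gives the acyclic 8-isovalerate F4. CrCl2 at high dilution closes the ring to the seco ester F5, which lactonises in the flask and comes back to the route at 18. The price is a δ-acyloxy group on the allylchromium, which can be lost by 1,4-elimination.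

Further compounds

F1 | step 7 | (2S)-2-{(2R)-2-methyl-3-oxo-5-[(2Z)-4-oxobut-2-en-2-yl]-2,3-dihydrofuran-2-yl}-2-(triethylsilyloxy)acetaldehyde | O=C/C=C(/C)C1=CC(=O)[C@](C)(O1)[C@H](O[Si](CC)(CC)CC)C=O
F2 | step 7 | (2S)-2-hydroxy-2-{(2R)-2-methyl-3-oxo-5-[(2Z)-4-oxobut-2-en-2-yl]-2,3-dihydrofuran-2-yl}acetaldehyde | O=C/C=C(/C)C1=CC(=O)[C@](C)(O1)[C@H](O)C=O
F3 | step 7 | methyl (4R,5R)-3-bromo-4,5-dihydroxy-5-{(2R)-2-methyl-3-oxo-5-[(2Z)-4-oxobut-2-en-2-yl]-2,3-dihydrofuran-2-yl}-2-methylidenepentanoate (C3 epimers) | O=C/C=C(/C)C1=CC(=O)[C@](C)(O1)[C@H](O)[C@@H](O)C(Br)C(=C)C(=O)OC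
F4 | step 10 | methyl (2Z,4S,5R)-2-(bromomethyl)-5-hydroxy-4-(3-methylbutanoyloxy)-5-{(2R)-2-methyl-3-oxo-5-[(2Z)-4-oxobut-2-en-2-yl]-2,3-dihydrofuran-2-yl}pent-2-enoate | O=C/C=C(/C)C1=CC(=O)[C@](C)(O1)[C@H](O)[C@@H](OC(=O)CC(C)C)/C=C(\CBr)C(=O)OC
F5 | step 10 | methyl (6R,7S,8S,9R,10R)-6,9-dihydroxy-8-(3-methylbutanoyloxy)-1-oxo-3,10-epoxygermacra-2,4(Z),11(13)-trien-12-oate | O[C@@H]1/C=C(/C)C2=CC(=O)[C@](C)(O2)[C@H](O)[C@@H](OC(=O)CC(C)C)[C@H]1C(=C)C(=O)OC
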